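**Retrosynthetic overview**

1. The route rests on the C3–C4 bond: C3 is a fully substituted carbinol (OH, CH2OH, C2) bonded to the benzylic CH2 C4 of ring A. Ring B is cut there into a C3 ketone and a C4 benzylic bromide (20), two electrophiles that SmI2 joins; ring B is the only ring made and it is closed last.
2. Keto ester 20 comes from alcohol 19, and 19 from the seven-membered benzylic lactone 15 (C4–O–C3(=O)). BnOCH2Li opens 15 at its carbonyl, which installs the CH2OBn arm on C3 and frees the C4 hydroxyl.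
3. C2 is made quaternary while the lactone ring is intact: enolate hydroxylation, silylation, then tert-butoxycarbonylation anti to ring E.
4. Lactone 12 comes from a rhodium-catalysed asymmetric conjugate addition (sets C1) of the ring A boronic acid 6 (from 6-bromovanillin) to the tribenzyl-gallate-type cinnamate 8, followed by lactonisation.
5. After ring closure: acidolysis of the tert-butyl ester and silyl ether, then hydrogenolysis of the five benzyl ethers.

Key step: step 15

Assumption: (S,S)-Ph-bod* is taken as the ligand hand that sends the aryl group to the α-si face of (E)-enoate 8, the sense this diene class shows with cyclic enones; if the adduct proved antipodal, the (R,R)-ligand would be used and nothing else changes.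
Assumption: 3,4,5-tris(benzyloxy)benzaldehyde (7) is taken as a commercial material.

**Route**

Step 1
Reactants: 1 6-bromovanillin
Product: 2 4-(benzyloxy)-2-bromo-5-methoxybenzaldehyde
Conditions: BnBr, K2CO3, DMF, 60 °C
Reagents that add atoms: benzyl bromide, BrCc1ccccc1
Why: Williamson etherification: the phenoxide, the only acidic site, is benzylated by SN2 while the aldehyde and aryl bromide are inert.

Step 2
Reactants: 2 4-(benzyloxy)-2-bromo-5-methoxybenzaldehyde
Product: 3 [4-(benzyloxy)-2-bromo-5-methoxyphenyl]methanol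
Conditions: NaBH4, MeOH/THF, 0 °C
Reagents that add atoms: none
Why: Borohydride reduction of the aldehyde should give the primary benzylic alcohol whose carbon becomes C4; nothing else in 2 is reducible under these conditions.

Step 3
Reactants: 3 [4-(benzyloxy)-2-bromo-5-methoxyphenyl]methanol
Product: 4 tert-butyldimethylsilyl ether of 3
Conditions: t-BuMe2SiCl, imidazole, DMF, rt
Reagents that add atoms: tert-butyldimethylsilyl chloride, CC(C)(C)[Si](C)(C)Cl
Why: Imidazole-promoted silylation masks the alcohol so that it cannot quench the aryllithium of step 4 or the arylrhodium species of step 6.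

Step 4
Reactants: 4 tert-butyldimethylsilyl ether of 3
Product: 6 [5-(benzyloxy)-2-({[tert-butyl(dimethyl)silyl]oxy}methyl)-4-methoxyphenyl]boronic acid, via aryllithium 5 (not isolated)
Conditions: B(Oi-Pr)3 present, then n-BuLi, THF, −78 °C (in situ quench); 1 M HCl to pH 5, 0 °C
Reagents that add atoms: triisopropyl borate, CC(C)OB(OC(C)C)OC(C)C; water, O
Why: Bromine–lithium exchange followed by borylation; with the borate present from the start the aryllithium 5 should be trapped before a 1,4-silyl shift from oxygen to carbon (retro-Brook rearrangement) can occur, and mild hydrolysis releases the boronic acid.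

Step 5
Reactants: 7 3,4,5-tris(benzyloxy)benzaldehyde
Product: 8 methyl (2E)-3-[3,4,5-tris(benzyloxy)phenyl]prop-2-enoate
Conditions: (MeO)2P(O)CH2CO2Me, NaH, THF, 0 °C → rt
Reagents that add atoms: trimethyl phosphonoacetate, COC(=O)CP(=O)(OC)OC
Why: Horner–Wadsworth–Emmons olefination with a stabilised phosphonate should give the (E)-enoate needed for face-selective arylation.

Step 6
Reactants: 8 methyl (2E)-3-[3,4,5-tris(benzyloxy)phenyl]prop-2-enoate; 6 ring A boronic acid
Product: 9 methyl (3S)-3-[5-(benzyloxy)-2-({[tert-butyl(dimethyl)silyl]oxy}methyl)-4-methoxyphenyl]-3-[3,4,5-tris(benzyloxy)phenyl]propanoate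
Conditions: [RhCl(C2H4)2]2 (2.5 mol %), (S,S)-Ph-bod* [(1S,4S)-2,5-diphenylbicyclo[2.2.2]octa-2,5-diene] (5.5 mol %), KOH (0.2 equiv), 6 (2 equiv), dioxane/H2O 10:1, 50 °C
Reagents that add atoms: none
Why: Hayashi–Miyaura conjugate arylation (transmetalation of 6 to a monovalent rhodium hydroxide, enoate insertion, hydrolysis of the oxa-π-allyl); the chiral diene steers the ring A aryl group to the α-si face of the enoate, which sets C1 as (S).

Step 7
Reactants: 9 conjugate adduct
Product: 11 (3S)-3-[5-(benzyloxy)-2-(hydroxymethyl)-4-methoxyphenyl]-3-[3,4,5-tris(benzyloxy)phenyl]propanoic acid, via hydroxy ester 10 (not isolated)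
Conditions: Bu4NF, THF, 0 °C → rt; then LiOH, MeOH/H2O, 40 °C; 1 M HCl to pH 4, 0 °C
Reagents that add atoms: lithium hydroxide, [Li+].[OH-]
Why: Fluoride desilylation followed by saponification should give the hydroxy acid under basic conditions, avoiding the acid-induced ionisation of the para-alkoxybenzyl alcohol that would invite Friedel–Crafts attack by ring E.

Step 8
Reactants: 11 hydroxy acid
Product: 12 (5S)-7-(benzyloxy)-8-methoxy-5-[3,4,5-tris(benzyloxy)phenyl]-4,5-dihydro-2-benzoxepin-3(1H)-one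
Conditions: EDC·HCl, DMAP (cat.), CH2Cl2 (5 mM), rt
Reagents that add atoms: none
Why: Steglich-type carbodiimide lactonisation at high dilution should close the benzo-fused seven-membered lactone under neutral conditions, and the stereocentre is not involved.

Step 9
Reactants: 12 lactone
Product: 13 (4R,5S)-7-(benzyloxy)-4-hydroxy-8-methoxy-5-[3,4,5-tris(benzyloxy)phenyl]-4,5-dihydro-2-benzoxepin-3(1H)-one
Conditions: NaN(SiMe3)2, THF, −78 °C; 2-(phenylsulfonyl)-3-phenyloxaziridine, −78 °C; AcOH
Reagents that add atoms: 2-(phenylsulfonyl)-3-phenyloxaziridine, O=S(=O)(c1ccccc1)N1OC1c1ccccc1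
Why: Davis oxidation of the sodium lactone enolate, with oxygen expected to enter anti to the C5 aryl group; the configuration at C4 is not critical because this carbon is planarised again in step 11.

Step 10
Reactants: 13 α-hydroxy lactone
Product: 14 (4R,5S)-7-(benzyloxy)-8-methoxy-4-[(triethylsilyl)oxy]-5-[3,4,5-tris(benzyloxy)phenyl]-4,5-dihydro-2-benzoxepin-3(1H)-one
Conditions: Et3SiCl, imidazole, DMF, rt
Reagents that add atoms: chlorotriethylsilane, CC[Si](Cl)(CC)CC
Why: Silylation of the unhindered secondary alcohol; the triethylsilyl ether is non-chelating, survives the enolate and organolithium steps, and can be removed together with the tert-butyl ester in step 16.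

Step 11
Reactants: 14 α-silyloxy lactone
Product: 15 tert-butyl (4S,5S)-7-(benzyloxy)-8-methoxy-3-oxo-4-[(triethylsilyl)oxy]-5-[3,4,5-tris(benzyloxy)phenyl]-1,3,4,5-tetrahydro-2-benzoxepine-4-carboxylate
Conditions: LiN(i-Pr)2, THF, −78 °C; Boc2O, −78 → −30 °C; AcOH
Reagents that add atoms: di-tert-butyl dicarbonate, CC(C)(C)OC(=O)OC(=O)OC(C)(C)C
Why: C-acylation (tert-butoxycarbonylation) of the lithium enolate; allylic strain with the silyloxy group turns the C5 aryl group pseudoaxial, so the electrophile should approach the opposite face and place CO2t-Bu trans and the silyloxy group cis to ring E, which is the (S) configuration of C2 in the target.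

Step 12
Reactants: 16 benzyl chloromethyl ether
Product: 17 tributyl[(benzyloxy)methyl]stannane
Conditions: Bu3SnH, LiN(i-Pr)2, THF, 0 °C; then 16, −78 °C → rt
Reagents that add atoms: tributyltin hydride, CCCC[SnH](CCCC)CCCC
Why: SN2 alkylation of the stannyl anion by the chloromethyl ether is the standard entry to α-alkoxymethyl stannanes.

Step 13
Reactants: 15 lactone tert-butyl ester; 17 tributyl[(benzyloxy)methyl]stannane
Product: 19 tert-butyl (2S)-4-(benzyloxy)-2-{(S)-[5-(benzyloxy)-2-(hydroxymethyl)-4-methoxyphenyl][3,4,5-tris(benzyloxy)phenyl]methyl}-3-oxo-2-[(triethylsilyl)oxy]butanoate, via (benzyloxy)methyllithium 18 (not isolated)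
Conditions: 17, n-BuLi, THF, −78 °C; then 15, −78 °C; AcOH, −78 °C
Reagents that add atoms: none
Why: Tin–lithium exchange gives the α-alkoxy organolithium 18, which should add to the s-cis lactone carbonyl (acyl substitution with the benzylic alkoxide as leaving group) while the tert-butyl ester is too hindered to react and the neopentyl-type ketone formed is shielded from a second addition; C1 and C2 are not touched.

Step 14
Reactants: 19 hydroxy keto ester
Product: 20 tert-butyl (2S)-4-(benzyloxy)-2-{(S)-[5-(benzyloxy)-2-(bromomethyl)-4-methoxyphenyl][3,4,5-tris(benzyloxy)phenyl]methyl}-3-oxo-2-[(triethylsilyl)oxy]butanoate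
Conditions: CBr4, PPh3 (added in portions), CH2Cl2, −20 → 0 °C; filtered through a short silica pad and used at once
Reagents that add atoms: carbon tetrabromide, BrC(Br)(Br)Br
Why: Appel bromination of the primary benzylic alcohol under neutral conditions leaves the silyl ether, tert-butyl ester and ketone alone; the para-alkoxybenzyl bromide ionises easily and is therefore not stored.

Step 15
Reactants: 20 bromo keto ester
Product: 22 tert-butyl (1S,2S,3R)-7-(benzyloxy)-3-[(benzyloxy)methyl]-3-hydroxy-6-methoxy-2-[(triethylsilyl)oxy]-1-[3,4,5-tris(benzyloxy)phenyl]-1,2,3,4-tetrahydronaphthalene-2-carboxylate, via benzylsamarium diiodide 21 (not isolated)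
Conditions: SmI2 (2.5 equiv, 0.1 M in THF), −78 °C, 20 added over 1 h (inverse addition, final 5 mM), then → −20 °C; sat. aq. NH4Cl
Reagents that add atoms: none
Why: Two single-electron transfers from divalent samarium should convert the C4–Br bond, through the benzyl radical, into benzylsamarium 21, whose carbon adds to the C3 ketone; this is an intramolecular Barbier reaction, closest to the known SmI2 cyclisations of halo ketones and SmI2 benzylations of ketones. Ring B is closed by 6-exo-trig attack of C4 on C3. The new stereocentre C3 is controlled by a six-membered chelate in which trivalent samarium bridges the ketone oxygen and the ester carbonyl oxygen, so that C3=O eclipses the C2–CO2t-Bu bond and the CH2OBn arm lies between the silyloxy group and C1; C4 is held on C1 through ring A and can reach only the ketone face turned toward C1, which leaves the C3 oxygen cis to the ester and trans to the silyloxy group. The step needs chemoselectivity (C–Br reduction before ketyl formation, and addition to the ketone rather than the ester) and facial selectivity. The first is secured by the fast reduction of a benzylic bromide in THF without HMPA or a proton source and by the bulk and low electrophilicity of the tert-butyl ester; the second by the chelate together with the non-coordinating silyl ether. Slow inverse addition at low temperature keeps the bromide concentration low so that coupling of two benzyl units is suppressed.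

Step 16
Reactants: 22 cyclised tetralin
Product: 23 (1S,2S,3R)-7-(benzyloxy)-3-[(benzyloxy)methyl]-2,3-dihydroxy-6-methoxy-1-[3,4,5-tris(benzyloxy)phenyl]-1,2,3,4-tetrahydronaphthalene-2-carboxylic acid
Conditions: CF3CO2H/CH2Cl2 1:4, H2O (5 equiv), anisole, 0 °C → rt
Reagents that add atoms: none
Why: Acidolysis: the tert-butyl ester is cleaved by alkyl–oxygen fission (insensitive to the crowding at the carbonyl) and the triethylsilyl ether is hydrolysed, while the absence of base avoids retro-aldol opening of the β-hydroxy acid and the benzyl ethers and stereocentres are untouched.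

Step 17
Reactants: 23 pentabenzyl dihydroxy acid
Product: 24 (1S,2S,3R)-2,3,7-trihydroxy-3-(hydroxymethyl)-6-methoxy-1-(3,4,5-trihydroxyphenyl)-1,2,3,4-tetrahydronaphthalene-2-carboxylic acid
Conditions: H2 (1 atm), Pd/C (10 wt % palladium on carbon), MeOH/EtOAc, rt; filtration and concentration under argon
Reagents that add atoms: none
Why: Hydrogenolysis of the five benzyl ethers; C1 and C4 carry no benzylic heteroatom, so nothing else is cleaved, and oxygen is excluded because the trihydroxyphenyl ring is easily oxidised.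

**Compound list**

1 | 6-bromovanillin (2-bromo-4-hydroxy-5-methoxybenzaldehyde) | COc1cc(C=O)c(Br)cc1O | starting material
2 | 4-(benzyloxy)-2-bromo-5-methoxybenzaldehyde | COc1cc(C=O)c(Br)cc1OCc1ccccc1 | intermediate
3 | [4-(benzyloxy)-2-bromo-5-methoxyphenyl]methanol | COc1cc(CO)c(Br)cc1OCc1ccccc1 | intermediate
4 | {[4-(benzyloxy)-2-bromo-5-methoxyphenyl]methoxy}(tert-butyl)dimethylsilane | COc1cc(CO[Si](C)(C)C(C)(C)C)c(Br)cc1OCc1ccccc1 | intermediate
5 | [5-(benzyloxy)-2-({[tert-butyl(dimethyl)silyl]oxy}methyl)-4-methoxyphenyl]lithium | COc1cc(CO[Si](C)(C)C(C)(C)C)c([Li])cc1OCc1ccccc1 | intermediate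
6 | [5-(benzyloxy)-2-({[tert-butyl(dimethyl)silyl]oxy}methyl)-4-methoxyphenyl]boronic acid | COc1cc(CO[Si](C)(C)C(C)(C)C)c(B(O)O)cc1OCc1ccccc1 | intermediate
7 | 3,4,5-tris(benzyloxy)benzaldehyde | O=Cc1cc(OCc2ccccc2)c(OCc2ccccc2)c(OCc2ccccc2)c1 | starting material
8 | methyl (2E)-3-[3,4,5-tris(benzyloxy)phenyl]prop-2-enoate | COC(=O)/C=C/c1cc(OCc2ccccc2)c(OCc2ccccc2)c(OCc2ccccc2)c1 | intermediate
9 | methyl (3S)-3-[5-(benzyloxy)-2-({[tert-butyl(dimethyl)silyl]oxy}methyl)-4-methoxyphenyl]-3-[3,4,5-tris(benzyloxy)phenyl]propanoate | COc1cc(CO[Si](C)(C)C(C)(C)C)c(cc1OCc1ccccc1)[C@H](c1cc(OCc2ccccc2)c(OCc2ccccc2)c(OCc2ccccc2)c1)CC(=O)OC | intermediate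
10 | methyl (3S)-3-[5-(benzyloxy)-2-(hydroxymethyl)-4-methoxyphenyl]-3-[3,4,5-tris(benzyloxy)phenyl]propanoate | COc1cc(CO)c(cc1OCc1ccccc1)[C@H](c1cc(OCc2ccccc2)c(OCc2ccccc2)c(OCc2ccccc2)c1)CC(=O)OC | intermediate
11 | (3S)-3-[5-(benzyloxy)-2-(hydroxymethyl)-4-methoxyphenyl]-3-[3,4,5-tris(benzyloxy)phenyl]propanoic acid | COc1cc(CO)c(cc1OCc1ccccc1)[C@H](c1cc(OCc2ccccc2)c(OCc2ccccc2)c(OCc2ccccc2)c1)CC(=O)O | intermediate
12 | (5S)-7-(benzyloxy)-8-methoxy-5-[3,4,5-tris(benzyloxy)phenyl]-4,5-dihydro-2-benzoxepin-3(1H)-one | COc1cc2c(cc1OCc1ccccc1)[C@H](c1cc(OCc3ccccc3)c(OCc3ccccc3)c(OCc3ccccc3)c1)CC(=O)OC2 | intermediate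
13 | (4R,5S)-7-(benzyloxy)-4-hydroxy-8-methoxy-5-[3,4,5-tris(benzyloxy)phenyl]-4,5-dihydro-2-benzoxepin-3(1H)-one | COc1cc2c(cc1OCc1ccccc1)[C@H](c1cc(OCc3ccccc3)c(OCc3ccccc3)c(OCc3ccccc3)c1)[C@@H](O)C(=O)OC2 | intermediate
14 | (4R,5S)-7-(benzyloxy)-8-methoxy-4-[(triethylsilyl)oxy]-5-[3,4,5-tris(benzyloxy)phenyl]-4,5-dihydro-2-benzoxepin-3(1H)-one | COc1cc2c(cc1OCc1ccccc1)[C@H](c1cc(OCc3ccccc3)c(OCc3ccccc3)c(OCc3ccccc3)c1)[C@@H](O[Si](CC)(CC)CC)C(=O)OC2 | intermediate
15 | tert-butyl (4S,5S)-7-(benzyloxy)-8-methoxy-3-oxo-4-[(triethylsilyl)oxy]-5-[3,4,5-tris(benzyloxy)phenyl]-1,3,4,5-tetrahydro-2-benzoxepine-4-carboxylate | COc1cc2c(cc1OCc1ccccc1)[C@H](c1cc(OCc3ccccc3)c(OCc3ccccc3)c(OCc3ccccc3)c1)[C@@](O[Si](CC)(CC)CC)(C(=O)OC(C)(C)C)C(=O)OC2 | intermediate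
16 | benzyl chloromethyl ether | ClCOCc1ccccc1 | starting material
17 | tributyl[(benzyloxy)methyl]stannane | CCCC[Sn](CCCC)(CCCC)COCc1ccccc1 | intermediate
18 | (benzyloxy)methyllithium | [Li]COCc1ccccc1 | intermediate
19 | tert-butyl (2S)-4-(benzyloxy)-2-{(S)-[5-(benzyloxy)-2-(hydroxymethyl)-4-methoxyphenyl][3,4,5-tris(benzyloxy)phenyl]methyl}-3-oxo-2-[(triethylsilyl)oxy]butanoate | COc1cc(CO)c(cc1OCc1ccccc1)[C@H](c1cc(OCc2ccccc2)c(OCc2ccccc2)c(OCc2ccccc2)c1)[C@@](O[Si](CC)(CC)CC)(C(=O)OC(C)(C)C)C(=O)COCc1ccccc1 | intermediate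
20 | tert-butyl (2S)-4-(benzyloxy)-2-{(S)-[5-(benzyloxy)-2-(bromomethyl)-4-methoxyphenyl][3,4,5-tris(benzyloxy)phenyl]methyl}-3-oxo-2-[(triethylsilyl)oxy]butanoate | COc1cc(CBr)c(cc1OCc1ccccc1)[C@H](c1cc(OCc2ccccc2)c(OCc2ccccc2)c(OCc2ccccc2)c1)[C@@](O[Si](CC)(CC)CC)(C(=O)OC(C)(C)C)C(=O)COCc1ccccc1 | intermediate
21 | benzylsamarium diiodide (trivalent samarium) formed from 20 by replacement of Br | COc1cc(C[Sm](I)I)c(cc1OCc1ccccc1)[C@H](c1cc(OCc2ccccc2)c(OCc2ccccc2)c(OCc2ccccc2)c1)[C@@](O[Si](CC)(CC)CC)(C(=O)OC(C)(C)C)C(=O)COCc1ccccc1 | intermediate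
22 | tert-butyl (1S,2S,3R)-7-(benzyloxy)-3-[(benzyloxy)methyl]-3-hydroxy-6-methoxy-2-[(triethylsilyl)oxy]-1-[3,4,5-tris(benzyloxy)phenyl]-1,2,3,4-tetrahydronaphthalene-2-carboxylate | COc1cc2c(cc1OCc1ccccc1)[C@H](c1cc(OCc3ccccc3)c(OCc3ccccc3)c(OCc3ccccc3)c1)[C@@](O[Si](CC)(CC)CC)(C(=O)OC(C)(C)C)[C@](O)(COCc1ccccc1)C2 | intermediate
23 | (1S,2S,3R)-7-(benzyloxy)-3-[(benzyloxy)methyl]-2,3-dihydroxy-6-methoxy-1-[3,4,5-tris(benzyloxy)phenyl]-1,2,3,4-tetrahydronaphthalene-2-carboxylic acid | COc1cc2c(cc1OCc1ccccc1)[C@H](c1cc(OCc3ccccc3)c(OCc3ccccc3)c(OCc3ccccc3)c1)[C@@](O)(C(=O)O)[C@](O)(COCc1ccccc1)C2 | intermediate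
24 | (1S,2S,3R)-2,3,7-trihydroxy-3-(hydroxymethyl)-6-methoxy-1-(3,4,5-trihydroxyphenyl)-1,2,3,4-tetrahydronaphthalene-2-carboxylic acid (CNP0174537.1) | COc1cc2c(cc1O)[C@H](c1cc(O)c(O)c(O)c1)[C@@](O)(C(=O)O)[C@](O)(CO)C2 | target

**Step count**

Total: 17 steps. Longest linear sequence: 15 steps (steps 1–4, 6–11, 13–17).

**Steps most likely to fail**

1. Step 15 (SmI2 ring closure). Electron transfer to the chelating α-oxygenated keto ester may compete with C–Br reduction and lead to loss of the α-oxygen substituents; two benzyl units may couple; the ketone may be attacked on the wrong face. Fallback, setting out from 19 and coming back at 24: the C3–C4 bond is made by ketyl–aldehyde pinacol coupling instead. Alcohol 19 is oxidised with Dess–Martin periodinane (NaHCO3, CH2Cl2) to the keto aldehyde F1. SmI2 (THF, t-BuOH, −78 °C) should couple the two carbonyls through a samarium-bridged intermediate to the cis-3,4-diol F2. H2 over Pd/C with a trace of AcOH should remove the five benzyl ethers and hydrogenolyse the electron-rich benzylic C4–OH, giving the debenzylated tert-butyl ester F3. CF3CO2H/H2O then cleaves the tert-butyl ester and the silyl ether to give 24.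

2. Step 13 (lactone opening). Addition to the neopentyl-type lactone carbonyl may be too slow at the temperature at which 18 is stable, or a second addition may occur. Fallback, setting out from 15 and coming back at 20: the carbon nucleophile is given an aldehyde instead of an ester. i-Bu2AlH (CH2Cl2, −78 °C) should reduce the lactone, but not the tert-butyl ester, to the lactol F4. Excess 18 adds to its open hydroxy aldehyde form to give the diol F5 as a mixture of C3 epimers. Appel bromination at −20 °C should take only the primary benzylic hydroxyl and give the bromo alcohol F6, and Dess–Martin oxidation of the secondary alcohol then gives 20.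

3. Step 11 (quaternisation of C2). O-acylation or low conversion may result because the bulky dicarbonate has to attack a fully substituted enolate carbon. Fallback, setting out from 14 and coming back at 15: the small electrophile CO2 is used. The lithium enolate of 14 is carboxylated with CO2 gas at −78 °C, anti to ring E, to give after cold acidic work-up the carboxylic acid F7, which is esterified with O-tert-butyl-N,N'-diisopropylisourea (CH2Cl2, rt) to 15.

**Further compounds**

F1 | step 15 | tert-butyl (2S)-4-(benzyloxy)-2-{(S)-[5-(benzyloxy)-2-formyl-4-methoxyphenyl][3,4,5-tris(benzyloxy)phenyl]methyl}-3-oxo-2-[(triethylsilyl)oxy]butanoate | COc1cc(C=O)c(cc1OCc1ccccc1)[C@H](c1cc(OCc2ccccc2)c(OCc2ccccc2)c(OCc2ccccc2)c1)[C@@](O[Si](CC)(CC)CC)(C(=O)OC(C)(C)C)C(=O)COCc1ccccc1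
F2 | step 15 | tert-butyl (1S,2S,3S,4S)-7-(benzyloxy)-3-[(benzyloxy)methyl]-3,4-dihydroxy-6-methoxy-2-[(triethylsilyl)oxy]-1-[3,4,5-tris(benzyloxy)phenyl]-1,2,3,4-tetrahydronaphthalene-2-carboxylate | COc1cc2c(cc1OCc1ccccc1)[C@H](c1cc(OCc3ccccc3)c(OCc3ccccc3)c(OCc3ccccc3)c1)[C@@](O[Si](CC)(CC)CC)(C(=O)OC(C)(C)C)[C@](O)(COCc1ccccc1)[C@H]2O
F3 | step 15 | tert-butyl (1S,2S,3R)-3,7-dihydroxy-3-(hydroxymethyl)-6-methoxy-2-[(triethylsilyl)oxy]-1-(3,4,5-trihydroxyphenyl)-1,2,3,4-tetrahydronaphthalene-2-carboxylate | COc1cc2c(cc1O)[C@H](c1cc(O)c(O)c(O)c1)[C@@](O[Si](CC)(CC)CC)(C(=O)OC(C)(C)C)[C@](O)(CO)C2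
F4 | step 13 | tert-butyl (3RS,4S,5S)-7-(benzyloxy)-3-hydroxy-8-methoxy-4-[(triethylsilyl)oxy]-5-[3,4,5-tris(benzyloxy)phenyl]-1,3,4,5-tetrahydro-2-benzoxepine-4-carboxylate | COc1cc2c(cc1OCc1ccccc1)[C@H](c1cc(OCc3ccccc3)c(OCc3ccccc3)c(OCc3ccccc3)c1)[C@@](O[Si](CC)(CC)CC)(C(=O)OC(C)(C)C)C(O)OC2
F5 | step 13 | tert-butyl (2S,3RS)-4-(benzyloxy)-2-{(S)-[5-(benzyloxy)-2-(hydroxymethyl)-4-methoxyphenyl][3,4,5-tris(benzyloxy)phenyl]methyl}-3-hydroxy-2-[(triethylsilyl)oxy]butanoate | COc1cc(CO)c(cc1OCc1ccccc1)[C@H](c1cc(OCc2ccccc2)c(OCc2ccccc2)c(OCc2ccccc2)c1)[C@@](O[Si](CC)(CC)CC)(C(=O)OC(C)(C)C)C(O)COCc1ccccc1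
F6 | step 13 | tert-butyl (2S,3RS)-4-(benzyloxy)-2-{(S)-[5-(benzyloxy)-2-(bromomethyl)-4-methoxyphenyl][3,4,5-tris(benzyloxy)phenyl]methyl}-3-hydroxy-2-[(triethylsilyl)oxy]butanoate | COc1cc(CBr)c(cc1OCc1ccccc1)[C@H](c1cc(OCc2ccccc2)c(OCc2ccccc2)c(OCc2ccccc2)c1)[C@@](O[Si](CC)(CC)CC)(C(=O)OC(C)(C)C)C(O)COCc1ccccc1
F7 | step 11 | (4R,5S)-7-(benzyloxy)-8-methoxy-3-oxo-4-[(triethylsilyl)oxy]-5-[3,4,5-tris(benzyloxy)phenyl]-1,3,4,5-tetrahydro-2-benzoxepine-4-carboxylic acid (same spatial arrangement as 15) | COc1cc2c(cc1OCc1ccccc1)[C@H](c1cc(OCc3ccccc3)c(OCc3ccccc3)c(OCc3ccccc3)c1)[C@@](O[Si](CC)(CC)CC)(C(=O)O)C(=O)OC2
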